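The vessel is closed, stirred and held at one temperature, and two earlier runs stand behind the two new recipes.

| setting | red | teal | south | east |
|---|---|---|---|---|
| electrophile | 1 M | 1 M | 1.0 M | 1.0 M |
| nucleophile | 1.2 equiv | 1.9 equiv | 1.30 equiv | 2.60 equiv |
| remark | run made earlier | run made earlier |  |  |
| time |  |  | 12 h | 12 h |

| run | time / h | electrophile / % | target / % |
|---|---|---|---|
| red | 0.500 | 79 | 18 |
| red | 0.833 | 73 | 21 |
| red | 1.50 | 62 | 27 |
| red | 3.00 | 56 | 33 |
| red | 6.00 | 47 | 36 |
| teal | 0.500 | 68 | 25 |
| teal | 0.833 | 62 | 28 |
| teal | 1.50 | 47 | 34 |
| teal | 3.00 | 36 | 38 |
| teal | 6.00 | 27 | 30 |

(each reading ± 2 percentage points)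

- part of the electrophile that has reacted at the end, south
- part of the electrophile that has reacted at the end, east
- what raising the equivalents of nucleophile from its lowest to its highest value here does to the part of the electrophile that has reacted (changes below 5 percentage points count as none) (no change / it rises / it falls)



I ask first which number must be known well. The rate matters little: the red run's early half-life of electrophile reads 1.47 h, short against the 12 h allowed, so a moderate error in it should barely move the end. The starting concentration is 1.0 M, as in both runs, so it asks for no correction. So I turn to where the flask stops. Suppose each electrophile reacted takes two nucleophile, and each part missing from the sum of electrophile and target takes one more. By 6.00 h the red run has then spent a reckoned 1.23 against its 1.2 equiv, and the teal run 1.89 against its 1.9 equiv, each level with its charge within the scatter of the readings. So I take nucleophile as the limiting reagent and expect little from further hours.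

The number I carry is the nucleophile cost, the equivalents charged per fraction of electrophile reacted at the stop: 2.26 in the red run and 2.60 in the teal run. It grows with the charge, so I draw a straight line through both. That line gives south a cost of 2.31 and 56.2 % reacted, and east a cost of 2.94 and 88.4 % reacted. A slip of 2 percentage points in the last red reading moves south by about 2.1 points.

The forecast, reasoning that “something is dying with time”, gives 62 % for south, above my figure, 88 % for east, and for the trend: it rises.

South gives 54.6 % and east 90.6 %; with the equivalents raised from the lowest to the highest value, the part reacted goes as follows: it rises, by 36 points.

    nucleophile + acid set free ⇌ protonated nucleophile, settled at all times (K = 1900 L mol⁻¹)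
    nucleophile + target → over-reaction product (k = 0.560 L mol⁻¹ h⁻¹)
    electrophile + nucleophile ⇌ acid set free + target (K = 1.60, k = 0.470 L mol⁻¹ h⁻¹)

South ends with 0.81 % of its nucleophile free, less than the 45 % of its electrophile. The cost works out at 2.38 in south and 2.87 in east. For a neighbour of east charged with 0.650 equiv, the line gives a cost of 2.00 and 32.5 % reacted; that flask reaches 30.3 %, with 0.887 % of its nucleophile still free.

(The earlier runs and the new flask were generated by integration on assumed constants, and the scatter is random.)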